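Ring C is opened between C2 and C3 by way of a flav-2-ene. The feature exploited is that C2 carries both O1 and ring B, so it is an ester carbon in disguise (ring B acid on the ring A phenol), while C3–C4 is an ortho allyl arm on ring A. One titanium-mediated carbonyl–olefin metathesis turns this olefinic aryl ester into the 2-aryl-4H-chromene, forming C2=C3 and the pyran ring together. Syn hydroboration of that enol ether with an enantiopure borane then sets the 2,3-trans (2R,3S) pair. Silyl ethers at O7 and O3' against benzyl ethers at O5 and O4' direct the two gallates before global hydrogenolysis.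

Key step: step 9

Remark: compounds 1, 8 and 17 are taken as purchased, and monoisopinocampheylborane (IpcBH2) as made beforehand from (+)-α-pinene; the pinene antipode is assigned by analogy with 1-arylcycloalkenes.

Step 1
Reactants: 1 2,4,6-trihydroxybenzaldehyde
Product: 2 2,6-dihydroxy-4-[(triisopropylsilyl)oxy]benzaldehyde
Conditions: TIPSCl (1.05 equiv), imidazole, DMF, 0 °C
Reagents that add atoms: triisopropylsilyl chloride, CC(C)[Si](Cl)(C(C)C)C(C)C
Why: The 4-hydroxyl is the only one not hydrogen-bonded to the formyl group and is the least hindered, so the bulky silyl chloride should react there (regioselective O-silylation).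

Step 2
Reactants: 2 2,6-dihydroxy-4-[(triisopropylsilyl)oxy]benzaldehyde
Product: 3 2-(benzyloxy)-6-hydroxy-4-[(triisopropylsilyl)oxy]benzaldehyde
Conditions: BnBr (1.05 equiv), K2CO3, acetone, 50 °C
Reagents that add atoms: benzyl bromide, BrCc1ccccc1
Why: Williamson etherification of one of the two equivalent chelated hydroxyls; after the first benzylation the remaining hydroxyl is held in a stronger hydrogen bond to the aldehyde, which should stop the reaction at the mono-ether.

Step 3
Reactants: 3 2-(benzyloxy)-6-hydroxy-4-[(triisopropylsilyl)oxy]benzaldehyde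
Product: 4 3-(benzyloxy)-2-formyl-5-[(triisopropylsilyl)oxy]phenyl tert-butyl carbonate
Conditions: Boc2O, i-Pr2NEt, DMAP (cat.), THF, 0 °C to rt
Reagents that add atoms: di-tert-butyl dicarbonate, CC(C)(C)OC(=O)OC(=O)OC(C)(C)C
Why: DMAP-catalysed O-acylation of the phenol gives the aryl carbonate that later triggers ortho-quinone methide formation.

Step 4
Reactants: 4 3-(benzyloxy)-2-formyl-5-[(triisopropylsilyl)oxy]phenyl tert-butyl carbonate
Product: 5 3-(benzyloxy)-2-(hydroxymethyl)-5-[(triisopropylsilyl)oxy]phenyl tert-butyl carbonate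
Conditions: BH3·THF, THF, −10 °C; pH 7 buffer work-up
Reagents that add atoms: none
Why: Borane reduces the aldehyde through a neutral borate ester, so no free alkoxide is formed that could start carbonate migration (chemoselective carbonyl reduction).

Step 5
Reactants: 5 3-(benzyloxy)-2-(hydroxymethyl)-5-[(triisopropylsilyl)oxy]phenyl tert-butyl carbonate
Product: 7 2-allyl-3-(benzyloxy)-5-[(triisopropylsilyl)oxy]phenol, via ortho-quinone methide 6 (not isolated)
Conditions: vinylmagnesium bromide (2.5 equiv), THF, −78 °C to 0 °C; aq NH4Cl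
Reagents that add atoms: vinylmagnesium bromide, C=C[Mg]Br
Why: The first equivalent deprotonates the alcohol, the Boc group migrates to the benzylic oxygen and is expelled to give ortho-quinone methide 6, which takes up the vinyl nucleophile at the exocyclic carbon (anionic ortho-quinone methide generation and 1,4-addition).

Step 6
Reactants: 8 4-(benzyloxy)-3-hydroxybenzaldehyde
Product: 9 4-(benzyloxy)-3-[(triisopropylsilyl)oxy]benzaldehyde
Conditions: TIPSCl, imidazole, DMF, rt
Reagents that add atoms: triisopropylsilyl chloride, CC(C)[Si](Cl)(C(C)C)C(C)C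
Why: Standard O-silylation of the only free phenol.

Step 7
Reactants: 9 4-(benzyloxy)-3-[(triisopropylsilyl)oxy]benzaldehyde
Product: 10 4-(benzyloxy)-3-[(triisopropylsilyl)oxy]benzoic acid
Conditions: NaClO2, NaH2PO4, 2-methyl-2-butene, t-BuOH/H2O, rt
Reagents that add atoms: sodium chlorite, [Na+].[O-]Cl=O
Why: Pinnick oxidation converts the aldehyde to the acid without touching the aryl silyl or benzyl ether.

Step 8
Reactants: 7 2-allyl-3-(benzyloxy)-5-[(triisopropylsilyl)oxy]phenol, 10 4-(benzyloxy)-3-[(triisopropylsilyl)oxy]benzoic acid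
Product: 11 2-allyl-3-(benzyloxy)-5-[(triisopropylsilyl)oxy]phenyl 4-(benzyloxy)-3-[(triisopropylsilyl)oxy]benzoate
Conditions: DCC, DMAP (cat.), CH2Cl2, 0 °C to rt
Reagents that add atoms: none
Why: Steglich esterification joins the ring A phenol and the ring B acid and so creates the future O1–C2 bond.

Step 9
Reactants: 11 2-allyl-3-(benzyloxy)-5-[(triisopropylsilyl)oxy]phenyl 4-(benzyloxy)-3-[(triisopropylsilyl)oxy]benzoate
Product: 13 5-(benzyloxy)-2-{4-(benzyloxy)-3-[(triisopropylsilyl)oxy]phenyl}-7-[(triisopropylsilyl)oxy]-4H-chromene, via acyclic enol ether 12 (not isolated)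
Conditions: Cp2Ti(μ-CH2)(μ-Cl)AlMe2 (Tebbe reagent, 4 equiv), pyridine (cat.), THF, −40 °C to 25 °C, then reflux; aq NaOH quench, basic alumina
Reagents that add atoms: none
Why: Cp2Ti=CH2 released from the reagent first methylenates the only carbonyl group, the aryl ester, through an oxatitanacyclobutane to give enol ether 12; on heating, further titanium methylidene exchanges with the terminal allyl alkene to give a titanium alkylidene at C3, which adds across the 1,1-disubstituted enol ether and cycloreverts, forming C2=C3 with loss of ethene. The closest known reaction type is the tandem ester methylenation/olefin metathesis of olefinic esters to cyclic enol ethers (olefinic ester cyclization). The six-membered pyran ring is closed by ring-closing olefin metathesis through a bicyclic titanacyclobutane, so the new double bond is endocyclic between C2 and C3. No stereocenter is formed here; C2 and C3 are left as a planar enol ether for step 10. The step needs carbonyl methylenation before metathesis, and cyclization rather than allyl-to-propenyl isomerization or oligomerization; the single carbonyl group, the terminal alkene as the only site for alkylidene exchange, and the ortho placement of ester oxygen and allyl group on ring A (only a six-membered ring is within reach) should secure this.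

Step 10
Reactants: 13 5-(benzyloxy)-2-{4-(benzyloxy)-3-[(triisopropylsilyl)oxy]phenyl}-7-[(triisopropylsilyl)oxy]-4H-chromene
Product: 15 (2R,3S)-5-(benzyloxy)-2-{4-(benzyloxy)-3-[(triisopropylsilyl)oxy]phenyl}-7-[(triisopropylsilyl)oxy]chroman-3-ol, via flavan-3-yl(isopinocampheyl)borane 14 (not isolated)
Conditions: IpcBH2 [from (+)-α-pinene, 1.5 equiv], THF, −25 °C; then 30% H2O2, aq NaOAc, 0 °C to rt
Reagents that add atoms: hydrogen peroxide, OO
Why: Syn addition of H–B across C2=C3 places boron on C3 (β to the ring oxygen) and hydrogen on C2, and oxidation with retention gives the 2,3-trans alcohol, while the isopinocampheyl group selects the alkene face (reagent-controlled asymmetric hydroboration), the (2R,3S) sense being assigned by analogy with 1-arylcycloalkenes, which give the spatially corresponding trans-2-arylcycloalkanols.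

Step 11
Reactants: 15 (2R,3S)-5-(benzyloxy)-2-{4-(benzyloxy)-3-[(triisopropylsilyl)oxy]phenyl}-7-[(triisopropylsilyl)oxy]chroman-3-ol
Product: 16 (2R,3S)-5-(benzyloxy)-2-[4-(benzyloxy)-3-hydroxyphenyl]chromane-3,7-diol
Conditions: TBAF (2.2 equiv), AcOH (2.2 equiv), THF, 0 °C
Reagents that add atoms: none
Why: Fluoride cleaves both aryl silyl ethers while acetic acid buffers the phenoxides, and the benzyl ethers are untouched (desilylation).

Step 12
Reactants: 16 (2R,3S)-5-(benzyloxy)-2-[4-(benzyloxy)-3-hydroxyphenyl]chromane-3,7-diol, 17 3,4,5-tris(benzyloxy)benzoyl chloride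
Product: 18 (2R,3S)-5-(benzyloxy)-2-{4-(benzyloxy)-3-[3,4,5-tris(benzyloxy)benzoyloxy]phenyl}-3-hydroxychroman-7-yl 3,4,5-tris(benzyloxy)benzoate
Conditions: 17 (2.1 equiv), Et3N (2.5 equiv), CH2Cl2, −20 °C to 0 °C
Reagents that add atoms: none
Why: With amine base and no acyl-transfer catalyst the two phenols (O7 and O3') should be acylated much faster than the hindered secondary 3-hydroxyl (phenol-selective O-acylation with an acid chloride).

Step 13
Reactants: 18 (2R,3S)-5-(benzyloxy)-2-{4-(benzyloxy)-3-[3,4,5-tris(benzyloxy)benzoyloxy]phenyl}-3-hydroxychroman-7-yl 3,4,5-tris(benzyloxy)benzoate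
Product: 19 catechin 7,3'-di-O-gallate
Conditions: H2 (1 atm), Pd(OH)2/C, THF/EtOAc, rt
Reagents that add atoms: none
Why: Hydrogenolysis removes all eight benzyl ethers under neutral conditions that should leave the aryl gallate esters and the benzylic C2–O1 bond intact and give no base to drive 3'-to-4' acyl migration.

Compound list
1 | 2,4,6-trihydroxybenzaldehyde | O=Cc1c(O)cc(O)cc1O | starting material
2 | 2,6-dihydroxy-4-[(triisopropylsilyl)oxy]benzaldehyde | O=Cc1c(O)cc(O[Si](C(C)C)(C(C)C)C(C)C)cc1O | intermediate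
3 | 2-(benzyloxy)-6-hydroxy-4-[(triisopropylsilyl)oxy]benzaldehyde | O=Cc1c(O)cc(O[Si](C(C)C)(C(C)C)C(C)C)cc1OCc1ccccc1 | intermediate
4 | 3-(benzyloxy)-2-formyl-5-[(triisopropylsilyl)oxy]phenyl tert-butyl carbonate | O=Cc1c(OC(=O)OC(C)(C)C)cc(O[Si](C(C)C)(C(C)C)C(C)C)cc1OCc1ccccc1 | intermediate
5 | 3-(benzyloxy)-2-(hydroxymethyl)-5-[(triisopropylsilyl)oxy]phenyl tert-butyl carbonate | OCc1c(OC(=O)OC(C)(C)C)cc(O[Si](C(C)C)(C(C)C)C(C)C)cc1OCc1ccccc1 | intermediate
6 | 5-(benzyloxy)-6-methylidene-3-[(triisopropylsilyl)oxy]cyclohexa-2,4-dien-1-one (ortho-quinone methide, not isolated) | C=C1C(OCc2ccccc2)=CC(O[Si](C(C)C)(C(C)C)C(C)C)=CC1=O | intermediate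
7 | 2-allyl-3-(benzyloxy)-5-[(triisopropylsilyl)oxy]phenol | C=CCc1c(O)cc(O[Si](C(C)C)(C(C)C)C(C)C)cc1OCc1ccccc1 | intermediate
8 | 4-(benzyloxy)-3-hydroxybenzaldehyde | O=Cc1ccc(OCc2ccccc2)c(O)c1 | starting material
9 | 4-(benzyloxy)-3-[(triisopropylsilyl)oxy]benzaldehyde | O=Cc1ccc(OCc2ccccc2)c(O[Si](C(C)C)(C(C)C)C(C)C)c1 | intermediate
10 | 4-(benzyloxy)-3-[(triisopropylsilyl)oxy]benzoic acid | OC(=O)c1ccc(OCc2ccccc2)c(O[Si](C(C)C)(C(C)C)C(C)C)c1 | intermediate
11 | 2-allyl-3-(benzyloxy)-5-[(triisopropylsilyl)oxy]phenyl 4-(benzyloxy)-3-[(triisopropylsilyl)oxy]benzoate | C=CCc1c(OC(=O)c2ccc(OCc3ccccc3)c(O[Si](C(C)C)(C(C)C)C(C)C)c2)cc(O[Si](C(C)C)(C(C)C)C(C)C)cc1OCc1ccccc1 | intermediate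
12 | 2-allyl-1-(benzyloxy)-3-({1-[4-(benzyloxy)-3-(triisopropylsilyloxy)phenyl]ethenyl}oxy)-5-(triisopropylsilyloxy)benzene (acyclic enol ether, not isolated) | C=CCc1c(OC(=C)c2ccc(OCc3ccccc3)c(O[Si](C(C)C)(C(C)C)C(C)C)c2)cc(O[Si](C(C)C)(C(C)C)C(C)C)cc1OCc1ccccc1 | intermediate
13 | 5-(benzyloxy)-2-{4-(benzyloxy)-3-[(triisopropylsilyl)oxy]phenyl}-7-[(triisopropylsilyl)oxy]-4H-chromene | CC(C)[Si](C(C)C)(C(C)C)Oc1cc(OCc3ccccc3)c2c(c1)OC(c1ccc(OCc3ccccc3)c(O[Si](C(C)C)(C(C)C)C(C)C)c1)=CC2 | intermediate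
14 | [(2S,3S)-5-(benzyloxy)-2-{4-(benzyloxy)-3-[(triisopropylsilyl)oxy]phenyl}-7-[(triisopropylsilyl)oxy]chroman-3-yl][(1R,2S,3R,5R)-isopinocampheyl]borane (not isolated) | CC(C)[Si](C(C)C)(C(C)C)Oc1cc(OCc3ccccc3)c2c(c1)O[C@H](c1ccc(OCc3ccccc3)c(O[Si](C(C)C)(C(C)C)C(C)C)c1)[C@@H](B[C@@H]1C[C@@H]3C[C@H]([C@H]1C)C3(C)C)C2 | intermediate
15 | (2R,3S)-5-(benzyloxy)-2-{4-(benzyloxy)-3-[(triisopropylsilyl)oxy]phenyl}-7-[(triisopropylsilyl)oxy]chroman-3-ol | CC(C)[Si](C(C)C)(C(C)C)Oc1cc(OCc3ccccc3)c2c(c1)O[C@H](c1ccc(OCc3ccccc3)c(O[Si](C(C)C)(C(C)C)C(C)C)c1)[C@@H](O)C2 | intermediate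
16 | (2R,3S)-5-(benzyloxy)-2-[4-(benzyloxy)-3-hydroxyphenyl]chromane-3,7-diol | Oc1cc(OCc3ccccc3)c2c(c1)O[C@H](c1ccc(OCc3ccccc3)c(O)c1)[C@@H](O)C2 | intermediate
17 | 3,4,5-tris(benzyloxy)benzoyl chloride | O=C(Cl)c1cc(OCc2ccccc2)c(OCc2ccccc2)c(OCc2ccccc2)c1 | starting material
18 | (2R,3S)-5-(benzyloxy)-2-{4-(benzyloxy)-3-[3,4,5-tris(benzyloxy)benzoyloxy]phenyl}-3-hydroxychroman-7-yl 3,4,5-tris(benzyloxy)benzoate | O=C(Oc1cc(OCc3ccccc3)c2c(c1)O[C@H](c1ccc(OCc3ccccc3)c(OC(=O)c3cc(OCc4ccccc4)c(OCc4ccccc4)c(OCc4ccccc4)c3)c1)[C@@H](O)C2)c1cc(OCc2ccccc2)c(OCc2ccccc2)c(OCc2ccccc2)c1 | intermediate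
19 | catechin 7,3'-di-O-gallate, (2R,3S) | O=C(Oc1cc(O)c2c(c1)O[C@H](c1ccc(O)c(OC(=O)c3cc(O)c(O)c(O)c3)c1)[C@@H](O)C2)c1cc(O)c(O)c(O)c1 | target

Total step count: 13. Longest linear sequence: 11 steps (steps 1–5 and 8–13).

Steps most likely to fail

Step 9. The titanium alkylidene may fail to engage the hindered aryl-substituted enol ether, so the reaction stalls after methylenation, or the allyl group may isomerize before ring closure. Fallback: setting out from 11, the ester is only methylenated (Cp2Ti(μ-CH2)(μ-Cl)AlMe2, 1.3 equiv, THF/pyridine, −40 °C to 0 °C) and enol ether 12 is isolated on basic alumina. The ring is then closed by ruthenium-catalysed ring-closing metathesis with second-generation Grubbs catalyst, (H2IMes)(PCy3)Cl2Ru=CHPh, in toluene at 70 °C with 1,4-benzoquinone to suppress alkene migration. The route is rejoined at 13.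

Step 10. Facial discrimination by the chiral borane may be poor on this heavily substituted enol ether. Fallback: setting out from 13, hydroboration with BH3·SMe2 and oxidation with H2O2/NaOAc should give the racemic trans alcohol, that is 15 together with the enantiomeric (2S,3R)-alcohol F1. Lipase-catalysed acetylation (Burkholderia cepacia lipase, vinyl acetate, MTBE) is expected, by the empirical rule for secondary alcohols and the behaviour of trans-2-arylcycloalkanols, to convert F1 into the (2S,3R)-acetate F2. Unreacted 15 is separated and the route is rejoined at 15.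

Step 12. Acylation may not stop at the two phenols and may reach the 3-hydroxyl, or remain incomplete. Fallback: setting out from 15, the 3-hydroxyl is benzylated first with benzyl 2,2,2-trichloroacetimidate and catalytic TfOH (CH2Cl2/cyclohexane, 0 °C) to give the 3-O-benzyl ether F3. Desilylation (TBAF/AcOH, THF) gives the 3-O-benzyl diphenol F4. Exhaustive acylation with 17 (Et3N, DMAP, CH2Cl2) gives the 3-O-benzyl bis-gallate F5, and hydrogenolysis (H2, Pd(OH)2/C, THF/EtOAc) removes all nine benzyl groups. The route is rejoined at 19.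

Further compounds
F0 | step 9 | none | none
F1 | step 10 | (2S,3R)-5-(benzyloxy)-2-{4-(benzyloxy)-3-[(triisopropylsilyl)oxy]phenyl}-7-[(triisopropylsilyl)oxy]chroman-3-ol | CC(C)[Si](C(C)C)(C(C)C)Oc1cc(OCc3ccccc3)c2c(c1)O[C@@H](c1ccc(OCc3ccccc3)c(O[Si](C(C)C)(C(C)C)C(C)C)c1)[C@H](O)C2
F2 | step 10 | (2S,3R)-5-(benzyloxy)-2-{4-(benzyloxy)-3-[(triisopropylsilyl)oxy]phenyl}-7-[(triisopropylsilyl)oxy]chroman-3-yl acetate | CC(C)[Si](C(C)C)(C(C)C)Oc1cc(OCc3ccccc3)c2c(c1)O[C@@H](c1ccc(OCc3ccccc3)c(O[Si](C(C)C)(C(C)C)C(C)C)c1)[C@H](OC(C)=O)C2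
F3 | step 12 | (2R,3S)-3,5-bis(benzyloxy)-2-{4-(benzyloxy)-3-[(triisopropylsilyl)oxy]phenyl}-7-[(triisopropylsilyl)oxy]chromane | CC(C)[Si](C(C)C)(C(C)C)Oc1cc(OCc3ccccc3)c2c(c1)O[C@H](c1ccc(OCc3ccccc3)c(O[Si](C(C)C)(C(C)C)C(C)C)c1)[C@@H](OCc1ccccc1)C2
F4 | step 12 | (2R,3S)-3,5-bis(benzyloxy)-2-[4-(benzyloxy)-3-hydroxyphenyl]chroman-7-ol | Oc1cc(OCc3ccccc3)c2c(c1)O[C@H](c1ccc(OCc3ccccc3)c(O)c1)[C@@H](OCc1ccccc1)C2
F5 | step 12 | (2R,3S)-3,5-bis(benzyloxy)-2-{4-(benzyloxy)-3-[3,4,5-tris(benzyloxy)benzoyloxy]phenyl}chroman-7-yl 3,4,5-tris(benzyloxy)benzoate | O=C(Oc1cc(OCc3ccccc3)c2c(c1)O[C@H](c1ccc(OCc3ccccc3)c(OC(=O)c3cc(OCc4ccccc4)c(OCc4ccccc4)c(OCc4ccccc4)c3)c1)[C@@H](OCc1ccccc1)C2)c1cc(OCc2ccccc2)c(OCc2ccccc2)c(OCc2ccccc2)c1
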